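**Retrosynthetic overview**
1. Target ⇒ shikimate-type allylic bis-benzoate (C1=C2 alkene, 3-OBz, 7-OBz, free 4,5-diol). The last step forms the C2–O bond by a singlet-oxygen ene reaction that shifts the double bond to C1=C6 and sets C2 anti to the 3-benzoate.
2. Bis-benzoate ⇒ acetal-protected allylic diol, by benzoylation of the only two free hydroxyls and then acetal cleavage.
3. Allylic diol ⇒ acetal-protected methyl shikimate, by ester reduction.
4. ⇒ (−)-shikimic acid, which supplies the carbocycle and the C3, C4 and C5 stereocentres. The only ring made is the temporary dioxane (BDA) ring in step 1, removed in step 4; no C–C bond is formed.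

Assumption: natural (−)-shikimic acid (3R,4S,5R) is taken as the cheap commercial starting material. Ring atoms keep shikimic acid numbering throughout (C1 bears the exocyclic carbon C7; C3, C4, C5 carry the original oxygens), so the target has the new hydroxyl at C2 and the alkene at C1=C6.

**Route**

Step 1
Reactants: 1 (−)-shikimic acid
Product: 3 methyl 4,5-O-[(2S,3S)-2,3-dimethoxybutane-2,3-diyl]shikimate (BDA acetal on the trans-4,5-diol; 3-OH free), via methyl shikimate 2 (not isolated)
Conditions: camphor-10-sulfonic acid (10 mol %), MeOH, reflux; then butane-2,3-dione, HC(OMe)3, reflux; Et3N quench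
Reagents that add atoms: methanol CO; butane-2,3-dione CC(=O)C(C)=O; trimethyl orthoformate COC(OC)OC
Why: Fischer esterification followed by Ley butane-2,3-diacetal formation, which under thermodynamic control bridges only the trans-diequatorial 4,5-diol (both OMe axial, acetal carbons S,S) and leaves the pseudoaxial allylic 3-OH free; no ring stereocentre is touched.

Step 2
Reactants: 3 methyl 4,5-O-[(2S,3S)-2,3-dimethoxybutane-2,3-diyl]shikimate
Product: 4 BDA-protected allylic diol (C1 carries CH2OH; 3-OH free; ring configuration as in 1)
Conditions: iBu2AlH (4.5 equiv), CH2Cl2, −78 → −20 °C; aq. potassium sodium tartrate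
Reagents that add atoms: none
Why: iBu2AlH 1,2-reduction of the conjugated ester to the allylic alcohol at low temperature; the acetal and the alkene are inert and the free 3-OH only consumes one hydride.

Step 3
Reactants: 4 BDA-protected allylic diol
Product: 5 BDA-protected 3,7-di-O-benzoate
Conditions: BzCl (2.6 equiv), pyridine, 4-(dimethylamino)pyridine (cat.), CH2Cl2, 0 °C → rt
Reagents that add atoms: benzoyl chloride O=C(Cl)c1ccccc1
Why: exhaustive acyl transfer under nucleophilic catalysis onto the only two free hydroxyls, so both benzoates of the target are placed without site selection; C3 keeps its configuration because its C–O bond is not broken.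

Step 4
Reactants: 5 BDA-protected 3,7-di-O-benzoate
Product: 6 [(3R,4S,5R)-3-(benzoyloxy)-4,5-dihydroxycyclohex-1-en-1-yl]methyl benzoate
Conditions: CF3CO2H/H2O (9:1), 0 °C → rt, 15 min
Reagents that add atoms: none
Why: acid hydrolysis of the bis-ketal (standard BDA removal), fast enough in aqueous CF3CO2H that the benzoates should neither hydrolyse nor migrate; no stereocentre is involved.

Step 5
Reactants: 6 [(3R,4S,5R)-3-(benzoyloxy)-4,5-dihydroxycyclohex-1-en-1-yl]methyl benzoate
Product: 8 [(3R,4S,5R,6S)-5-(benzoyloxy)-3,4,6-trihydroxycyclohex-1-en-1-yl]methyl benzoate (target), via allylic hydroperoxide 7 (not isolated)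
Conditions: O2, 5,10,15,20-tetrakis(pentafluorophenyl)porphyrin (1 mol %), white LEDs, CDCl3, 0 °C; then PPh3 (1.2 equiv), 0 °C → rt
Reagents that add atoms: dioxygen O=O
Why: Proposed new method: a Schenck ene hydroxylation used as a 1,3-transposing allylic oxidation on an alkene flanked by two allylic benzoates, a substrate class on which, to my knowledge, it has not been shown; singlet oxygen attacks C2 from the face anti to the pseudoaxial 3-benzoate and the perepoxide-like transition state can only take the pseudoaxial C6–H on that face (C3–H is pseudoequatorial and α-acyloxy, the C7 hydrogens are α-acyloxy and on the less substituted side), so C2–O forms trans to the 3-OBz while the alkene moves to C1=C6, the concerted path avoids cations that the benzoates would capture, and PPh3 reduces the hydroperoxide with retention; closest known reaction type: the Schenck ene reaction of trisubstituted cycloalkenes (cis effect) followed by phosphine reduction.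

**Compound list**
1 | (−)-shikimic acid | O=C(O)C1=C[C@@H](O)[C@@H](O)[C@H](O)C1 | starting material
2 | methyl shikimate | COC(=O)C1=C[C@@H](O)[C@@H](O)[C@H](O)C1 | intermediate
3 | methyl 4,5-O-[(2S,3S)-2,3-dimethoxybutane-2,3-diyl]shikimate | COC(=O)C1=C[C@@H](O)[C@H]2O[C@](C)(OC)[C@@](C)(OC)O[C@@H]2C1 | intermediate
4 | BDA-protected allylic diol (7-OH, 3-OH) | OCC1=C[C@@H](O)[C@H]2O[C@](C)(OC)[C@@](C)(OC)O[C@@H]2C1 | intermediate
5 | BDA-protected 3,7-di-O-benzoate | O=C(OCC1=C[C@@H](OC(=O)c2ccccc2)[C@H]3O[C@](C)(OC)[C@@](C)(OC)O[C@@H]3C1)c1ccccc1 | intermediate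
6 | [(3R,4S,5R)-3-(benzoyloxy)-4,5-dihydroxycyclohex-1-en-1-yl]methyl benzoate | O=C(OCC1=C[C@@H](OC(=O)c2ccccc2)[C@@H](O)[C@H](O)C1)c1ccccc1 | intermediate
7 | allylic hydroperoxide (as 8, with OOH in place of the new OH, same configuration) | O=C(OCC1=C[C@@H](O)[C@H](O)[C@H](OC(=O)c2ccccc2)[C@H]1OO)c1ccccc1 | intermediate
8 | [(3R,4S,5R,6S)-5-(benzoyloxy)-3,4,6-trihydroxycyclohex-1-en-1-yl]methyl benzoate | O=C(OCC1=C[C@@H](O)[C@H](O)[C@H](OC(=O)c2ccccc2)[C@H]1O)c1ccccc1 | target

**Totals**
Total steps: 5. Longest linear sequence: 5.

**Steps most likely to fail**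

Step 5 (the proposed ene hydroxylation). The alkene is deactivated by two allylic benzoates, so photooxygenation may be slow, and abstraction of an exocyclic C7–H could compete. The fallback uses known chemistry and replaces the pericyclic ene by a stepwise epoxide route; it sets out from 6 and comes back at 8. Compound 6 is epoxidised with 3-chloroperbenzoic acid (CH2Cl2, NaHCO3, 0 °C) on the face anti to the pseudoaxial 3-benzoate to give the 1,2-epoxide F1. F1 is opened with Me3SiOTf and 2,6-dimethylpyridine at −78 °C (cleavage of the tertiary C1–O bond, the hydroxyls being silylated in passing) and then treated with 1,8-diazabicyclo[5.4.0]undec-7-ene, which removes the anti-periplanar axial C6–H in the known epoxide-to-allylic-silyl-ether isomerisation, giving the tris(trimethylsilyl) ether F2. Citric acid in MeOH strips the silyl groups to give 8.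

Step 4 (acidic acetal cleavage beside two benzoates). The risk is 3→4 acyl migration or partial ester loss. The fallback swaps the acid-labile acetal for a fluoride-labile disiloxane; it sets out from 2 (isolated after the first stage of step 1) and comes back at 6. 1,3-Dichloro-1,1,3,3-tetraisopropyldisiloxane with imidazole in DMF bridges the trans-diequatorial 4,5-diol to give the disiloxane ester F3. iBu2AlH at −78 °C gives the disiloxane diol F4, BzCl/pyridine gives the disiloxane dibenzoate F5, and Et3N·3HF in THF (non-basic fluoride, so no acyl migration) releases 6.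

Step 1 (one-pot esterification and trans-selective acetalisation). The risk is incomplete esterification or acetal mixtures. The fallback differentiates O3 through the cis-3,4-diol instead; it sets out from 2 (isolated) and comes back at 6. Trimethyl orthobenzoate with camphor-10-sulfonic acid gives the cis-fused 3,4-orthobenzoate ester F6 (both epimers at the orthoester carbon). iBu2AlH at −78 °C gives the orthoester diol F7, and BzCl with 2,4,6-trimethylpyridine at −40 °C acylates only the primary hydroxyl to give the orthoester monobenzoate F8. Aqueous 80% AcOH then opens the orthoester to the axial ester and equatorial alcohol, which puts the benzoate on the pseudoaxial O3 and gives 6.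

**Further compounds**
F1 | step 5 | 1,2-epoxide of 6 (oxygen anti to the 3-benzoate) | O=C(OC[C@@]12O[C@@H]1[C@@H](OC(=O)c3ccccc3)[C@@H](O)[C@H](O)C2)c1ccccc1
F2 | step 5 | tris(trimethylsilyl) ether of 8 | O=C(OCC1=C[C@@H](O[Si](C)(C)C)[C@H](O[Si](C)(C)C)[C@H](OC(=O)c2ccccc2)[C@H]1O[Si](C)(C)C)c1ccccc1
F3 | step 4 | methyl 4,5-O-(1,1,3,3-tetraisopropyldisiloxane-1,3-diyl)shikimate | COC(=O)C1=C[C@@H](O)[C@H]2O[Si](C(C)C)(C(C)C)O[Si](C(C)C)(C(C)C)O[C@@H]2C1
F4 | step 4 | disiloxane-protected allylic diol | OCC1=C[C@@H](O)[C@H]2O[Si](C(C)C)(C(C)C)O[Si](C(C)C)(C(C)C)O[C@@H]2C1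
F5 | step 4 | disiloxane-protected 3,7-di-O-benzoate | O=C(OCC1=C[C@@H](OC(=O)c2ccccc2)[C@H]3O[Si](C(C)C)(C(C)C)O[Si](C(C)C)(C(C)C)O[C@@H]3C1)c1ccccc1
F6 | step 1 | methyl 3,4-O-(α-methoxybenzylidene)shikimate (orthoester, epimer mixture at the orthoester carbon) | COC(=O)C1=C[C@H]2OC(OC)(c3ccccc3)O[C@H]2[C@H](O)C1
F7 | step 1 | 3,4-orthobenzoate allylic diol (7-OH, 5-OH) | OCC1=C[C@H]2OC(OC)(c3ccccc3)O[C@H]2[C@H](O)C1
F8 | step 1 | 3,4-orthobenzoate 7-O-benzoate | O=C(OCC1=C[C@H]2OC(OC)(c3ccccc3)O[C@H]2[C@H](O)C1)c1ccccc1
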